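Start from the small charge: the midnight run holds a quarter of the winter run's starting material. Read the two larger runs first, and ask what they say about the catalyst.

| flask | starting material | coupling partner | catalyst | time |
|---|---|---|---|---|
| winter | 0.600 M | 0.660 M | 0.0120 M |  |
| spring | 0.600 M | 0.660 M | 0.00600 M |  |
| midnight | 0.150 M | 0.170 M | 0.0120 M | 4.7 h |

| winter run: time / h | winter run: [starting material] / M | spring run: time / h | spring run: [starting material] / M |
|---|---|---|---|
| 0.94 | 0.5799 | 0.94 | 0.5919 |
| 1.9 | 0.5275 | 1.9 | 0.5631 |
| 2.8 | 0.4562 | 2.8 | 0.5167 |
| 3.8 | 0.3662 | 3.8 | 0.4462 |
| 4.7 | 0.2934 | 4.7 | 0.3722 |

(scatter of a reading: 0.002 M)

1. the exponent of [catalyst] in the starting rate at the charge of the winter run (at the point where two percent of the starting material have become target)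
2. starting material in the midnight run at 4.7 h, as a share of the starting material charged

- Overall: starting material + coupling partner -> target, with catalyst as catalyst.
- Constant volume, constant temperature.
- Readings of a species count what is bound in complexes too.
- "The second partner" is coupling partner.
- An order is taken over about fifteen percent of the charge, up and down.

Turn the question round. Suppose that halving the catalyst halved the rate at every amount of target made. Then the spring run would take 2 times as long as the winter run to make any given amount. So compare the runs at one amount, not at one time.

The winter run has made 0.02010 M by 0.94 h, which is 3.35 % of its charge and near the asked point. A straight line between the spring run's first two readings reaches that amount at 1.34 h.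

Define the stretch as the mean rate of one run over that of another up to the same amount of target. For winter over spring it is 1.43. Proportion to the catalyst needs 2 and indifference needs 1, so this flask stands short of proportion. My exponent is the logarithm of the stretch over ln(2), or 0.516. That is a reading, since the scatter of 0.002 M sits on a spring step of 0.02880 M.

For midnight, assume the rate follows c(starting material) · c(coupling partner). Its stretch against the winter run is then 15.5. With the winter run's mean rate of 0.02138 M/h, I expect 95.7 % of the starting material at 4.7 h.

The forecast differs from me on both counts: it says 0.7 (0.5 to 0.88) and 94 % (87 % to 96.5 %). Its ground is “The slope does not depend on catalyst, but the intercept scales roughly with it.”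

The flask gives an exponent of 0.50, below the forecast's, and 92.2 % for the midnight run, inside the forecast's range.

    active catalyst + coupling partner ⇌ catalyst-reagent complex, settled at all times (3.770 /M)
    catalyst-reagent complex + starting material → target + active catalyst (7.020 /M/h)
    catalyst + coupling partner → active catalyst + coupling partner (2.012 /M/h)
    starting material + coupling partner + target → 2 target (1.915 /M²/h)

In the winter run the step from catalyst to active catalyst, an induction period with a time constant of 0.753 h at the charged coupling partner, was running as the target passed the asked point at 0.031 M/h; the spring run passed that amount at 0.022 M/h, a rate ratio of 1.40 at that point, where the stretch read up to 0.0201 M was 1.43. In the midnight run the same step had a time constant of 2.92 h and ran across the 4.7 h, in which the flask made 0.01163 M of target, less than the 0.0201 M of the winter run's first reading.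

The runs come from a simulation on assumed constants; noise was put on by code.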